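**Assumption:** Jaspaquinol has no stereocentres (it is achiral), so "single enantiomer" is read as the single (2E,6E) geometric isomer. Organometallics made in situ (organozinc, alkenylalanes) are not isolated and not numbered.

## Retrosynthetic overview

1. Target 11 ⇐ mono-O-Boc hydroquinone 10 by carbonate cleavage.
2. The ArCH2–C(sp2) bond of 10 is made by a new 1,4-addition of an (E)-alkenylalane to an o-quinone methide. The alane comes from syn-methylalumination of enyne 6 (sets 2E); the o-quinone methide comes from bis-Boc benzyl alcohol 9, made from gentisaldehyde 7.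
3. Enyne 6 ⇐ (E)-alkenyl iodide 3 + homopropargylzinc from 4 (Negishi sp2–sp3 coupling), then desilylation.
4. Iodide 3 ⇐ alkyne 2 by methylalumination/iodination (sets 6E); 2 ⇐ dihydro-β-ionone 1.
5. No ring is built: the trimethylcyclohexene ring arrives intact in 1 and the benzene ring in 7.

## Route

**Step 1**
Reactants: 1, dihydro-β-ionone [4-(2,6,6-trimethylcyclohex-1-en-1-yl)butan-2-one]
Product: 2, 2-(but-3-yn-1-yl)-1,3,3-trimethylcyclohex-1-ene
Conditions: LDA (1.05 eq), THF, −78 °C; ClP(O)(OEt)2, −78 °C → rt; then LDA (2.3 eq), THF, −78 °C → rt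
Reagents that add atoms: none (diethyl chlorophosphate is lost as phosphate)
Why: The kinetic CH3-side enolate is trapped as the enol phosphate and eliminated by LDA to the terminal alkyne (Negishi methyl ketone → alkyne protocol); no stereo-element is formed.

**Step 2**
Reactants: 2, 2-(but-3-yn-1-yl)-1,3,3-trimethylcyclohex-1-ene
Product: 3, 2-[(3E)-4-iodo-3-methylbut-3-en-1-yl]-1,3,3-trimethylcyclohex-1-ene
Conditions: Me3Al (2.0 eq), Cp2ZrCl2 (0.25 eq), CH2Cl2, 0 °C → rt; then I2 (1.2 eq), THF, −30 → 0 °C
Reagents that add atoms: trimethylaluminium, C[Al](C)C (CH3); iodine, II (I)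
Why: Negishi Zr-catalysed syn-methylalumination puts Me on the internal carbon and Al on the terminal carbon, cis to each other, and iodinolysis with retention gives the E-iodide (fixes the future 6E alkene); the tetrasubstituted ring alkene is inert.

**Step 3**
Reactants: 3, the (E)-alkenyl iodide; 4, (4-bromobut-1-yn-1-yl)trimethylsilane
Product: 5, trimethyl[(5E)-6-methyl-8-(2,6,6-trimethylcyclohex-1-en-1-yl)oct-5-en-1-yn-1-yl]silane
Conditions: 4, Mg, THF, then ZnBr2 (→ RZnBr); 3, Pd(PPh3)4 (5 mol %), THF, rt → 40 °C
Reagents that add atoms: none (all new atoms come from reactant 4)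
Why: Negishi alkenyl–alkyl cross-coupling proceeds with retention of the alkenyl iodide geometry, and the TMS group masks the acidic alkyne C–H.

**Step 4**
Reactants: 5, the TMS-enyne
Product: 6, 1,3,3-trimethyl-2-[(3E)-3-methyloct-3-en-7-yn-1-yl]cyclohex-1-ene
Conditions: K2CO3, MeOH, rt
Reagents that add atoms: none
Why: Methanolysis of the alkynyl C–Si bond (protodesilylation) leaves both alkenes untouched.

**Step 5**
Reactants: 7, 2,5-dihydroxybenzaldehyde (gentisaldehyde)
Product: 8, 2,5-bis[(tert-butoxycarbonyl)oxy]benzaldehyde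
Conditions: Boc2O (2.3 eq), i-Pr2NEt, DMAP (5 mol %), THF, 0 °C → rt
Reagents that add atoms: di-tert-butyl dicarbonate, CC(C)(C)OC(=O)OC(=O)OC(C)(C)C
Why: DMAP-catalysed O-acylation converts both phenols into aryl tert-butyl carbonates.

**Step 6**
Reactants: 8, the bis-Boc aldehyde
Product: 9, 2,5-bis[(tert-butoxycarbonyl)oxy]benzyl alcohol
Conditions: BH3·THF (1.0 eq), THF, 0 °C; MeOH quench, pH 7 work-up
Reagents that add atoms: none (hydride only)
Why: Neutral borane reduction of the aldehyde avoids a free alkoxide, so the ortho carbonate does not migrate prematurely, and aryl carbonates are not reduced at 0 °C.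

**Step 7 (new transformation)**
Reactants: 6, the terminal enyne; 9, the bis-Boc benzyl alcohol
Product: 10, tert-butyl 3-[(2E,6E)-3,7-dimethyl-9-(2,6,6-trimethylcyclohex-1-en-1-yl)nona-2,6-dien-1-yl]-4-hydroxyphenyl carbonate
Conditions: (a) 6, Me3Al (2.0 eq), Cp2ZrCl2 (0.25 eq), CH2Cl2, 0 °C → rt; volatiles including excess Me3Al removed in vacuo; toluene. (b) 9 (1.4 eq), t-BuMgCl (1.4 eq), THF, −78 °C, cannulated into (a) at −78 °C, then → 0 °C; cold Rochelle-salt work-up
Reagents that add atoms: trimethylaluminium, C[Al](C)C (the 3-methyl group)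
Why: Proposed new method: syn-methylalumination of 6 gives the (E)-alkenyl-AlMe2 (sets 2E); the magnesium alkoxide of 9 undergoes O→O Boc transfer to a phenoxide bearing a benzylic carbonate, which binds the Lewis-acidic alane and expels tert-butyl carbonate to unmask the o-quinone methide already O-coordinated to Al, and the alkenyl group (transferring in preference to methyl) is delivered to the exocyclic CH2 through a six-membered transition state with retention of alkene geometry, driven by re-aromatisation, giving only the ortho, linear product; closest known reaction types are capture of o-OBoc-benzyl-alkoxide-derived o-quinone methides by Grignard reagents, uncatalysed 1,4-addition of alkenyl/alkynylalanes to s-cis enones, and alkenylboronate addition to o-quinone methides.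

**Step 8**
Reactants: 10, mono-O-Boc jaspaquinol
Product: 11, jaspaquinol, 2-[(2E,6E)-3,7-dimethyl-9-(2,6,6-trimethylcyclohex-1-en-1-yl)nona-2,6-dien-1-yl]benzene-1,4-diol
Conditions: K2CO3 (2 eq), degassed MeOH, Ar, 0 °C → rt; aq. NH4Cl/Na2S2O4 work-up
Reagents that add atoms: none
Why: Base-mediated methanolysis of the aryl tert-butyl carbonate frees the second phenol without acid (no chroman formation, no alkene isomerisation), and exclusion of O2 plus a dithionite wash keeps the hydroquinone from oxidising to the quinone.

## Compound list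

1 | dihydro-β-ionone | CC(=O)CCC1=C(C)CCCC1(C)C | starting material
2 | 2-(but-3-yn-1-yl)-1,3,3-trimethylcyclohex-1-ene | C#CCCC1=C(C)CCCC1(C)C | intermediate
3 | 2-[(3E)-4-iodo-3-methylbut-3-en-1-yl]-1,3,3-trimethylcyclohex-1-ene | CC1=C(CC/C(C)=C/I)C(C)(C)CCC1 | intermediate
4 | (4-bromobut-1-yn-1-yl)trimethylsilane | C[Si](C)(C)C#CCCBr | starting material
5 | trimethyl[(5E)-6-methyl-8-(2,6,6-trimethylcyclohex-1-en-1-yl)oct-5-en-1-yn-1-yl]silane | CC1=C(CC/C(C)=C/CCC#C[Si](C)(C)C)C(C)(C)CCC1 | intermediate
6 | 1,3,3-trimethyl-2-[(3E)-3-methyloct-3-en-7-yn-1-yl]cyclohex-1-ene | CC1=C(CC/C(C)=C/CCC#C)C(C)(C)CCC1 | intermediate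
7 | 2,5-dihydroxybenzaldehyde | O=Cc1cc(O)ccc1O | starting material
8 | 2,5-bis[(tert-butoxycarbonyl)oxy]benzaldehyde | O=Cc1cc(OC(=O)OC(C)(C)C)ccc1OC(=O)OC(C)(C)C | intermediate
9 | 2,5-bis[(tert-butoxycarbonyl)oxy]benzyl alcohol | OCc1cc(OC(=O)OC(C)(C)C)ccc1OC(=O)OC(C)(C)C | intermediate
10 | tert-butyl 3-[(2E,6E)-3,7-dimethyl-9-(2,6,6-trimethylcyclohex-1-en-1-yl)nona-2,6-dien-1-yl]-4-hydroxyphenyl carbonate | CC1=C(CC/C(C)=C/CC/C(C)=C/Cc2cc(OC(=O)OC(C)(C)C)ccc2O)C(C)(C)CCC1 | intermediate
11 | jaspaquinol | CC1=C(CC/C(C)=C/CC/C(C)=C/Cc2cc(O)ccc2O)C(C)(C)CCC1 | target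

## Totals

Total steps: 8.
Longest linear sequence: 6 steps (1 → 2 → 3 → 5 → 6 → 10 → 11; steps 1, 2, 3, 4, 7, 8).

## Three steps most likely to fail

1. **Step 7 (proposed new alkenylalane / o-quinone methide addition).** Risks are o-quinone methide oligomerisation, competing methyl transfer and attack on the remaining carbonate. Fallback (known chemistry): couple the same alkenylalane with commercial 2,5-dimethoxybenzyl chloride under Ni(0) or Pd(0) catalysis (alkenylalane–benzyl halide cross-coupling), then oxidise with CAN to the quinone and reduce with Na2S2O4 to 11.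
2. **Step 1 (methyl ketone → terminal alkyne).** Risks are incomplete CH3-versus-CH2 selectivity in the kinetic enolisation and allene/internal-alkyne by-products. Fallback: drop the alkyne route for the first alkene. Horner–Wadsworth–Emmons olefination of 1 with triethyl phosphonoacetate (E-major, separate isomers), DIBAL-H reduction, PBr3 bromination, then alkylation with lithiated 1-(trimethylsilyl)propyne gives 5 directly and replaces steps 1–3.
3. **Step 6 (borane reduction to the o-OBoc benzyl alcohol 9).** Risk is premature Boc migration and o-quinone methide loss or over-reduction during reduction or work-up. Fallback: reverse the order. Reduce 7 to 2,5-dihydroxybenzyl alcohol (NaBH4) first, then install the two aryl carbonates phenoxide-selectively (Boc2O, aq. NaOH/Bu4NHSO4 phase transfer), so the aldehyde and the ortho carbonate never coexist.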